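Its constants are those of an exercise; the rest is arithmetic.

In a one-step world, starting material and coupling partner give target and the share asked for needs no reckoning. This flask has rivals for both.

- midnight: starting material 5.0 × 10⁻⁴ M; second substrate 0.200 equiv; gas 0.16 mM (held); temperature 25 °C; time 3.0 s
- dawn: starting material 5.0 × 10⁻⁴ M; second substrate 0.200 equiv; gas 0.16 mM (held); temperature 40 °C; time 3.0 s

    starting material + coupling partner → target (k1 = 1500 M⁻¹ s⁻¹, Ea1 = 46.0 kJ mol⁻¹)
    second substrate + coupling partner → second product (k2 = 57000 M⁻¹ s⁻¹, Ea2 = 22.0 kJ mol⁻¹)
    starting material + second substrate → cross product (k3 = 80 M⁻¹ s⁻¹, Ea3 = 39.0 kJ mol⁻¹)
    gas ⇌ coupling partner, rate k4*(csat - [coupling partner]) (k4 = 0.44 s⁻¹, csat = 0.16 mM)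
    (constants at 40 °C)

- at the start none of coupling partner is dissolved
- the list of constants is for 40 °C, to be carried to other temperatures by the activation energies

* which flask leads in share of target in all that became target or cross product ("all alike" within 1.5 percentage points) (midnight / dawn / all alike)
* share of target in all that became target or cross product, midnight
* share of target in all that became target or cross product, dawn

What must the end state be? Second substrate is used up, cross product has stopped, and starting material is still going on to target, so the share climbs with time and a reading at 3.0 s is a reading on the way.

Who takes the dissolved coupling partner first? At the start of dawn, second substrate removes it at 5.70 s⁻¹ per unit of partner, faster than starting material at 0.750 s⁻¹, and faster than the transfer coefficient 0.44 s⁻¹.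

Then what sets the pace? At that start the transfer is the rate-limiting step, and its inflow is at best 0.0704 mM s⁻¹. That gives 1.42 s, the clearing time: the charge of second substrate divided by the best inflow of coupling partner. The list gives the transfer no activation energy, so midnight and dawn share this clock.

What does it give? If second substrate falls evenly over the clearing time, it stands on average at half its charge, and dawn makes cross product worth 0.568% of the starting material. After clearing, coupling partner rises towards saturation, and dawn makes target worth 10.6%. So dawn's share is 94.9%. For midnight I divide target by 2.4 and cross product by 2.1, which gives 94.2%. The gap of 0.7 percentage points is smaller than the margin, so I say all alike.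

Isn't that inflow too kind? Yes: dissolved coupling partner lowers it, so I expect more cross product than this and shares below mine.

The forecast said all alike, with 91.3% for midnight and 90.6% for dawn, holding that “these effects nearly cancel”. The simulation gives all alike, with 91.2% for midnight and 90.8% for dawn.

Dawn was read at 2.11 clearing times and kept 2.19% of its second substrate. At 1.50 s, just past one clearing time, dawn still held 32.2%, and by 3.00 s its cross product had reached 0.935% against my 0.568%. With 0.500 equiv of second substrate and dawn otherwise unchanged, the clearing time becomes 3.55 s, longer than the 3.0 s allowed, so that flask is read at 0.845 clearing times. It kept 24% of its second substrate, made 3.26% target and 3.54% cross product, and its share stands at 48.0%.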